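I had no rate constants for gamma, but I had its charges and two runs.

all flasks: reagent 0.0132 M
- gamma: starting material 0.022 M; the very flask that is asked about, followed so far
- epsilon: starting material 0.011 M; run made earlier
- flask: starting material 0.022 M; time 10 h

| run | time / h | starting material / % | over-reaction product / % | target / % |
|---|---|---|---|---|
| gamma | 0.417 | 14.5 | 33.6 | 3.4 |
| gamma | 1.00 | 13.9 | 57.0 | 0.1 |
| gamma | 2.00 | 15.1 | 59.2 | 1.7 |
| gamma | 3.00 | 13.4 | 57.0 | 0.2 |
| epsilon | 1.00 | 1.1 | 85.5 | 1.4 |
| epsilon | 2.00 | 0 | 96.0 | 0.6 |
| epsilon | 3.00 | 0 | 98.9 | 0 |
| epsilon | 4.00 | 0 | 99.8 | 0.8 |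

(readings scatter by 1 percentage point)



- share of the starting material used up at 10 h
- over-reaction product at 10 h, in percent of the starting material charged

Epsilon, with more reagent than starting material, reached 99.8% over-reaction product at 4.00 h. In gamma the reagent is the limiting reagent. Its charge is 60.0% of the starting material charge. I call this fraction the reagent ceiling: the most over-reaction product that one reagent per product allows.

I reckoned gamma from both ends. The long end is the ceiling. The short end is the readings, 59.2% at 2.00 h and 57.0% at 3.00 h, the first of them close to the ceiling. Joining them, I expected the ceiling at the asked time. The starting material readings were flat, so I expected conversion between 84.9% and 86.6%.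

The forecast gave 86% conversion and 58% over-reaction product, less product than my ceiling. Its ground was that “its stall looks like reagent exhaustion, not slow kinetics”.

Gamma gave 85.2% conversion and 60.0% over-reaction product, with 0% of the reagent left at 10.0 h.

    starting material + reagent → intermediate A (k = 0.440 M⁻¹ s⁻¹)
    intermediate A → intermediate B (k = 0.00220 s⁻¹)
    starting material ⇌ intermediate C (K = 1.70, k = 0.00810 s⁻¹)
    intermediate B → target (k = 0.00150 s⁻¹)
    target → over-reaction product (k = 0.00820 s⁻¹)

The ceiling and gamma's result agree. I applied the same fraction to a neighbour flask, the same as gamma but with 0.0053 M reagent. Its ceiling is 24.1%. That flask gave 24.1% over-reaction product at 10.0 h, with 0% of its reagent left. Of its starting material charge, 47.8% stood as intermediate C and 28.1% as starting material.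

All runs are simulated with constants of no real substance; the scatter is artificial.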